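I began with an easy sum: if each target uses up one partner, the partner charged is a ceiling on target, 23.0 % of the charge for noon and 70.0 % for dusk. That partner is used up in this way was my assumption.

| flask | starting material | partner | second substrate | remark | time |
|---|---|---|---|---|---|
| ash | 1 M (fed, over 80 min) | 0.18 equiv | 1 equiv | run made earlier; the fed solution adds 0.25 times the starting volume |  |
| maple | 1 M (fed, over 80 min) | 0.45 equiv | 1 equiv | run made earlier; the fed solution adds 0.25 times the starting volume |  |
| cedar | 1.1 M (fed, over 80 min) | 0.70 equiv | 1 equiv | run made earlier; the fed solution adds 0.25 times the starting volume |  |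
| noon | 0.60 M | 0.230 equiv | 1.00 equiv | everything together at the start, the whole solution of starting material included, so that from the start the volume is larger by 0.25 times the starting volume | 80 min |
| dusk | 1.0 M (fed, over 80 min) | 0.700 equiv | 1.00 equiv | the fed solution adds 0.25 times the starting volume | 80 min |

- ash (time / min: target / %, starting material / %): 2.50: 0, 2; 8.00: 2, 8; 15.0: 2, 15; 20.0: 3, 23; 30.0: 5, 31; 40.0: 8, 41
- maple (time / min: target / %, starting material / %): 6.00: 0, 7; 12.0: 3, 14; 20.0: 9, 17; 25.0: 10, 26; 30.0: 8, 23; 40.0: 16, 29
- cedar (time / min: target / %, starting material / %): 4.00: 1, 6; 10.0: 3, 10; 20.0: 9, 12; 30.0: 18, 20; 40.0: 25, 23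

(readings scatter by 2 percentage points)

- amounts are per litre of the starting volume; all of the dose is in the solution fed
- where the amount of starting material changes, what is given in equivalents or mol% on it follows
- percentages count the whole charge, also what has not yet gone in

1. which one finishes higher in amount of target, in percent of the starting material charged ("neither" within 2 percentage points) (noon / dusk / neither)
2. amount of target at the end, in percent of the starting material charged, noon
3. amount of target at the end, in percent of the starting material charged, dusk

I then read how far the cedar run had gone towards its ceiling. At 40.0 min, target read 25 %, a single reading with its scatter, against 0.70 equiv of partner: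

D = ln(partner charged / (partner charged − target)) = 0.442

I call D the depth. I expected it to grow in proportion to the exposure, the concentration of starting material summed over time. In cedar the starting material rose from nothing to a reading of 0.225 M, so I took the exposure as a triangle:

exposure, cedar = 270 M·s

Now noon in slow motion. In the first instants the whole charge is in, at 0.480 M, so partner meets starting material at once. Through the middle I held that concentration, and by the end:

exposure, noon = 38.4 M·min
depth, noon = 3.77
target, noon = 22.5 %

By this reckoning 2.30 % of the partner charged was left at the end.

Dusk starts differently. In the first instants the starting material is just beginning to go in, and partner stands with second substrate. Through the middle I let it follow cedar, scaled by the charge. For the end I let the concentration hold at its level, which gives 3 times the exposure up to the middle: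

depth, dusk = 1.20
target, dusk = 49.0 %

The forecast, from the same runs, named dusk, with noon at 19 % (13 % to 25 %) and dusk at 47 % (37 % to 56 %): “Dusk has far more partner and higher concentration, so dusk clearly wins”. My two numbers stood a little above its two.

The flasks gave dusk as the higher, with noon at 18.2 % and dusk at 33.3 %.

    2 starting material → homo dimer (k = 1.20 × 10⁻⁷ L mol⁻¹ s⁻¹)
    starting material + partner → target (k = 0.00210 L mol⁻¹ s⁻¹)
    target ⇌ isomer of the product (K = 1.90, k = 6.10 × 10⁻⁶ s⁻¹)
    second substrate + partner → second product (k = 3.10 × 10⁻⁴ L mol⁻¹ s⁻¹)
    partner → decomposed reagent (k = 5.20 × 10⁻⁵ s⁻¹)
    starting material + second substrate → cross product (k = 7.90 × 10⁻⁵ L mol⁻¹ s⁻¹)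

Noon filled 0.792 of its ceiling and dusk 0.475, a depth of 0.644 for dusk against the 1.20 I built on cedar's 0.442. At the end dusk held 0.227 M of second product beside 0.266 M of target, while noon held 0.0145 M beside 0.0875 M, so second product per target was larger in dusk. Noon's end depth of 1.57, put on its neighbour with 0.140 equiv of partner, gives 11.1 %, and that flask ended at 11.2 %.

(All runs come from a simulation with made-up constants; noise was put on by code.)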